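## The problem

Target 27 joins two lignan-type halves through one methylene group. The western half is a 2-aryl-3-(hydroxymethyl)-4-benzyl tetrahydrofuran whose aryl group is 3-hydroxy-4-methoxyphenyl (ring A). The eastern half is a 2-aryl-3-(hydroxymethyl)-4-methoxy-2,3-dihydrobenzofuran whose benzo ring (ring B) carries the methylene at C6. The five stereocentres form two clusters: (2R,3S,4S) on the tetrahydrofuran (2,3-trans, 3,4-cis) and (2S,3R) on the dihydrobenzofuran (trans). The clusters are too far apart to control each other, so each needs its own source of absolute configuration; inside a cluster, tetrahydrofuran C2 can direct C3, C3 can direct C4, and dihydrobenzofuran C3 can direct C2. Ring B is a 1,2,3,5-tetrasubstituted arene whose two oxygens must be told apart, one ending as the C4 methyl ether and the other as ring oxygen O1. Two free phenols, two primary alcohols and two electron-rich benzylic ethers (tetrahydrofuran C2–O beside a para-methoxyaryl group, dihydrobenzofuran C2–O1 beside a para-hydroxyaryl group) rule out strong acid, late strong oxidants and forcing hydrogenolysis. The enabling feature is that dihydrobenzofuran C2 is the benzylic carbon of the 4-hydroxy-3-methoxyphenyl ring, para to its hydroxyl. Two-electron oxidation of that phenol turns C2 into the exocyclic carbon of a para-quinone methide, and the ring B oxygen ortho to C3a can add to it in a five-membered closure.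

## Retrosynthesis

**27 ⇒ 26.** No skeletal bond is cut. The ring A phenol is masked as a triisopropylsilyl ether and both primary alcohols as tert-butyldimethylsilyl ethers, so one buffered fluoride treatment ends the synthesis. Silyl rather than benzyl protection on ring A means no hydrogenolysis is needed once the dihydrobenzofuran exists.

**26 ⇒ 24 (through 25).** The O1–C2 bond of the dihydrobenzofuran is cut. Cutting C2–C3 or C3–C3a instead would require building a quaternary-flanked arene bond or an aldol-type union late, on the full skeleton. The O1–C2 cut removes one ring and one stereocentre and leaves diphenol 24, a 2,3-diarylpropyl silyl ether with a single stereocentre on that side. The forward step must oxidise only the guaiacyl phenol to quinone methide 25, let the ring B phenol add, and deliver the 2,3-trans ring under control of C3.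

**24 ⇒ 23 ⇒ 7 + 21.** The two phenols that must be free in 24 are carried as benzyl ethers in 23, removed by hydrogenolysis before the sensitive dihydrobenzofuran is made. The CH2–aryl bond between the tetrahydrofuran C4 methylene and ring B is then cut. This splits the molecule into halves of similar size, exocyclic alkene 7 and aryl bromide 21. Hydroboration of 7 gives borane 22, which couples directly, and the same operation sets C4. Cutting the C4–CH2 bond instead would need an enolate alkylation on a lactone and a linear sequence.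

**21 ⇒ 20 ⇒ 19 ⇒ 17 + 9.** The Cα–CH2 bond next to the future dihydrobenzofuran C3 is cut. Alkylation of the sodium enolate 18 of arylacetyl imide 17 with benzylic bromide 9 sets this centre under auxiliary control. Reduction to 20 and silylation give 21. Bromide 9 comes from alcohol 8. The alternative of adding the ring B aryl group to a preformed three-carbon unit has no comparably reliable asymmetric version for a 2,6-dioxygenated aryl group.

**17 ⇒ 15 ⇒ 14 ⇒ 13 ⇒ 12 ⇒ 11 ⇒ 10.** Acid 15 (activated as mixed anhydride 16) arises by one-carbon homologation of aldehyde 12 through enol ether 13 and aldehyde 14. The aldehyde of symmetric 10 is kept long enough to direct a chelation-controlled removal of one methyl group (11). This differentiates the two ring B oxygens in one step before the aldehyde is used for the homologation.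

**7 ⇒ 6 ⇒ 5.** The tetrahydrofuran C3–C4 bond is cut. A radical 5-exo-dig closure of epoxy propargyl ether 5 delivers the ring, the exocyclic methylene and the hydroxymethyl group together, with C3 set trans to the aryl group at C2. Ionic closures of triols give the ring but not the alkene handle.

**5 ⇒ 4 ⇒ 3 ⇒ 2 ⇒ 1.** Ether 5 comes from epoxy alcohol 4. A Sharpless kinetic resolution of racemic allylic alcohol 3 supplies 4, fixing the carbinol centre (future C2) and installing the epoxide in the same step. Alcohol 3 is the vinyl adduct of silylated isovanillin 2, made from 1.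

## Roads not taken

**Alternative 1:** Ring B would be built by benzannulation, cutting the arene bonds C7a–C3a and C4–C5. Heating cyclobutenone A1 with siloxyalkyne A2 would give, through vinylketene [2+2] addition, four-electron ring opening and six-electron electrocyclisation, resorcinol monosilyl ether A3.
- Merits: the substitution pattern of ring B is fixed by the mechanism, the two ring B oxygens emerge already differentiated, and the halves are joined in the ring-forming step. On convergence and on avoiding a late oxidation this road is better than the chosen one.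
- Weak points: A2 is an ynol silyl ether carrying two stereocentres, and A1 needs a cyclobutenone grafted onto the tetrahydrofuran half; both are longer to make than 7 and 21. The silyl ether of A3 must later be exchanged for methyl, and the thermal step must tolerate two benzylic ethers.
- Comparison: the chosen plan buys ring B with the right pattern and pays only one selective demethylation.

**Alternative 2:** The C3–C3a bond would be formed by oxidative ring contraction of flavanone A4. PhI(OAc)2 (trivalent iodine) with H2SO4 in trimethyl orthoformate attacks the enol ether at C3, the benzo ring migrates from C4 to C3 and C4 leaves as the methyl ester, giving trans ester A5.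
- Merits: both dihydrobenzofuran centres come from the single flavanone centre, the oxygen pattern is inherent, and A5 keeps the bromide for the same coupling. The eastern half would be several steps shorter than the nine steps from 10 to 21, and this must be conceded.
- Weak points: a 5-alkoxyflavanone such as A4 can open to the chalcone under the acidic conditions and lose its configuration before contraction. The guaiacyl ring has to be deactivated against the oxidant, and the ester must then be reduced and the protecting groups exchanged.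
- Comparison: the chosen plan sets against the shorter count an auxiliary-controlled C3 of predictable sense and a C2 that is set by equilibration.

**Alternative 3:** The tetrahydrofuran would be closed by cycloaddition, cutting C2–C3 and C4–C5. CsF converts α-chloro silylmethyl ether A7 into a non-stabilised carbonyl ylide that adds across butenolide A6 to give cis-fused lactone A8.
- Merits: the ring and its three centres form in one step, and the 3,4-cis relation is enforced by ring fusion. That is more secure than the face-selective hydroboration of the chosen plan.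
- Weak points: the regiochemistry of an unsymmetrical ylide and the orientation of its aryl terminus are not secured. A8 must then lose its lactone benzylic C–O bond by hydrogenolysis in the presence of two other benzylic C–O bonds, and the dihydrobenzofuran must be finished before the cycloaddition, which makes the route linear.
- Comparison: the chosen plan sets against the secure cis fusion a sterically controlled addition anti to the C3 substituent, backed by a hydrogenation fallback. It gains convergence and avoids a selective benzylic hydrogenolysis.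

Key step: step 19

Remark on the chemistry: alcohol 8 is taken as a purchased compound (otherwise two routine steps from vanillin). The oxirane carbon of 4 and 5 is destroyed in step 5, so only the carbinol centre matters. Any minor enantiomer carried from step 3 would become a separable diastereomer after step 17.

## Route

Step 1
Reactants: 1 isovanillin (3-hydroxy-4-methoxybenzaldehyde)
Product: 2 4-methoxy-3-[(triisopropylsilyl)oxy]benzaldehyde
Conditions: iPr3SiCl, imidazole, DMF, rt
Reagents that add atoms: chlorotriisopropylsilane CC(C)[Si](Cl)(C(C)C)C(C)C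
Why: Imidazole-promoted phenol silylation; the triisopropylsilyl ether should survive the alkoxide, radical, borane and aqueous-base steps ahead and falls to fluoride at the end.

Step 2
Reactants: 2 4-methoxy-3-[(triisopropylsilyl)oxy]benzaldehyde
Product: 3 rac-1-{4-methoxy-3-[(triisopropylsilyl)oxy]phenyl}prop-2-en-1-ol
Conditions: CH2=CHMgBr, THF, −78 → 0 °C; aq. NH4Cl
Reagents that add atoms: vinylmagnesium bromide C=C[Mg]Br
Why: Grignard 1,2-addition to the aldehyde; no stereocontrol is sought because the next step resolves the alcohol.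

Step 3
Reactants: 3 rac-1-{4-methoxy-3-[(triisopropylsilyl)oxy]phenyl}prop-2-en-1-ol
Product: 4 (S)-{4-methoxy-3-[(triisopropylsilyl)oxy]phenyl}[(2R)-oxiran-2-yl]methanol (erythro)
Conditions: Ti(OiPr)4 (cat.), diisopropyl L-(+)-tartrate, t-BuOOH (about 0.45 equiv), 4 Å sieves, CH2Cl2, −20 °C
Reagents that add atoms: tert-butyl hydroperoxide CC(C)(C)OO
Why: Sharpless kinetic resolution; with the L-(+)-tartrate the (R)-enantiomer of 3 is epoxidised much faster and gives the erythro epoxy alcohol, so stopping below half conversion should give 4 with the carbinol centre that becomes tetrahydrofuran C2. Unreacted (S)-3 is removed by chromatography.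

Step 4
Reactants: 4 (S)-{4-methoxy-3-[(triisopropylsilyl)oxy]phenyl}[(2R)-oxiran-2-yl]methanol
Product: 5 triisopropyl{2-methoxy-5-[(S)-[(2R)-oxiran-2-yl](prop-2-yn-1-yloxy)methyl]phenoxy}silane
Conditions: NaH, propargyl bromide, Bu4NI (cat.), THF, 0 °C
Reagents that add atoms: propargyl bromide C#CCBr
Why: Williamson etherification of the secondary alkoxide with a reactive propargylic halide at low temperature, which should outrun Payne rearrangement; the carbinol centre is not touched.

Step 5
Reactants: 5 triisopropyl{2-methoxy-5-[(S)-[(2R)-oxiran-2-yl](prop-2-yn-1-yloxy)methyl]phenoxy}silane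
Product: 6 [(2R,3S)-2-{4-methoxy-3-[(triisopropylsilyl)oxy]phenyl}-4-methylidenetetrahydrofuran-3-yl]methanol
Conditions: Cp2TiCl2, Zn dust, THF, rt (slow addition of 5); then 1 M HCl, 0 °C
Reagents that add atoms: none
Why: Cp2TiCl (trivalent titanium, formed in the flask) opens the epoxide reductively to the β-titanoxy secondary radical, which closes 5-exo-dig onto the alkyne; the vinyl radical is reduced and protonated on work-up. C3 is set trans to the C2 aryl group because the chair-like transition state keeps the aryl group pseudo-equatorial and the CH2OTi arm anti to it; this radical cyclisation of aryl epoxy propargyl ethers is a known entry to 2-aryl-3-hydroxymethyl-4-methylidene tetrahydrofurans.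

Step 6
Reactants: 6 [(2R,3S)-2-{4-methoxy-3-[(triisopropylsilyl)oxy]phenyl}-4-methylidenetetrahydrofuran-3-yl]methanol
Product: 7 tert-butyl{[(2R,3S)-2-{4-methoxy-3-[(triisopropylsilyl)oxy]phenyl}-4-methylidenetetrahydrofuran-3-yl]methoxy}dimethylsilane
Conditions: t-BuMe2SiCl, imidazole, DMF, rt
Reagents that add atoms: tert-butyldimethylsilyl chloride CC(C)(C)[Si](C)(C)Cl
Why: Standard silylation of a primary alcohol; the bulky ether also strengthens the facial bias at C4 in step 17.

Step 7
Reactants: 8 [4-(benzyloxy)-3-methoxyphenyl]methanol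
Product: 9 1-(benzyloxy)-4-(bromomethyl)-2-methoxybenzene
Conditions: PBr3, Et2O, 0 °C
Reagents that add atoms: phosphorus tribromide BrP(Br)Br
Why: Conversion of a benzylic alcohol into the bromide with PBr3; the electron-rich bromide is used at once in step 14.

Step 8
Reactants: 10 4-bromo-2,6-dimethoxybenzaldehyde
Product: 11 4-bromo-2-hydroxy-6-methoxybenzaldehyde
Conditions: BCl3 (1.1 equiv), CH2Cl2, −78 → 0 °C; H2O
Reagents that add atoms: none
Why: Chelation-directed ether cleavage; BCl3 bridges the aldehyde oxygen and one ortho methoxy oxygen and only that methyl group is lost, and because the two methoxy groups are equivalent a single monophenol results.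

Step 9
Reactants: 11 4-bromo-2-hydroxy-6-methoxybenzaldehyde
Product: 12 2-(benzyloxy)-4-bromo-6-methoxybenzaldehyde
Conditions: BnBr, K2CO3, DMF, 50 °C
Reagents that add atoms: benzyl bromide BrCc1ccccc1
Why: Williamson benzylation of the phenol; the benzyl ether withstands the base, hydride and coupling steps and is removed under neutral conditions in step 18.

Step 10
Reactants: 12 2-(benzyloxy)-4-bromo-6-methoxybenzaldehyde
Product: 13 1-(benzyloxy)-5-bromo-3-methoxy-2-(2-methoxyethenyl)benzene (E/Z mixture)
Conditions: Ph3P(CH2OMe)Cl, KOtBu, THF, 0 °C → rt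
Reagents that add atoms: (methoxymethyl)triphenylphosphonium chloride COC[P+](c1ccccc1)(c1ccccc1)c1ccccc1.[Cl-]
Why: Wittig methoxymethylenation, the first half of a one-carbon homologation; the small reactive ylide should cope with the two ortho substituents, and the alkene geometry is irrelevant.

Step 11
Reactants: 13 1-(benzyloxy)-5-bromo-3-methoxy-2-(2-methoxyethenyl)benzene
Product: 14 2-[2-(benzyloxy)-4-bromo-6-methoxyphenyl]acetaldehyde
Conditions: 2 M HCl, THF, 40 °C
Reagents that add atoms: water O
Why: Acid hydrolysis of the enol ether to the arylacetaldehyde, which is taken on crude because such aldehydes self-condense.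

Step 12
Reactants: 14 2-[2-(benzyloxy)-4-bromo-6-methoxyphenyl]acetaldehyde
Product: 15 2-[2-(benzyloxy)-4-bromo-6-methoxyphenyl]acetic acid
Conditions: NaClO2, NaH2PO4, 2-methyl-2-butene, t-BuOH/H2O, 0 °C → rt
Reagents that add atoms: sodium chlorite [Na+].[O-]Cl=O
Why: Pinnick oxidation; the alkene scavenger takes up hypochlorous acid so the electron-rich ring is not chlorinated.

Step 13
Reactants: 15 2-[2-(benzyloxy)-4-bromo-6-methoxyphenyl]acetic acid
Product: 17 (4R)-4-benzyl-3-{2-[2-(benzyloxy)-4-bromo-6-methoxyphenyl]acetyl}-1,3-oxazolidin-2-one, via mixed pivalic anhydride 16 (not isolated)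
Conditions: t-BuCOCl, Et3N, THF, −20 °C; then (R)-4-benzyl-1,3-oxazolidin-2-one, LiCl, −20 °C → rt
Reagents that add atoms: (4R)-4-benzyl-1,3-oxazolidin-2-one O=C1N[C@H](Cc2ccccc2)CO1
Why: N-acylation of the oxazolidinone through the mixed pivalic anhydride under the mild LiCl/Et3N protocol, which avoids a strong base on the acidic arylacetyl unit.

Step 14
Reactants: 17 (4R)-4-benzyl-3-{2-[2-(benzyloxy)-4-bromo-6-methoxyphenyl]acetyl}-1,3-oxazolidin-2-one; 9 1-(benzyloxy)-4-(bromomethyl)-2-methoxybenzene
Product: 19 (4R)-4-benzyl-3-[(2R)-2-[2-(benzyloxy)-4-bromo-6-methoxyphenyl]-3-[4-(benzyloxy)-3-methoxyphenyl]propanoyl]-1,3-oxazolidin-2-one, via sodium enolate 18 (not isolated)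
Conditions: NaN(SiMe3)2, THF, −78 °C; then 9, −78 → −30 °C
Reagents that add atoms: none
Why: Evans alkylation; the chelated (Z)-enolate is attacked by the benzylic bromide on the face opposite the benzyl group of the (R)-auxiliary, which should give the (2R) centre that becomes dihydrobenzofuran C3.

Step 15
Reactants: 19 (4R)-4-benzyl-3-[(2R)-2-[2-(benzyloxy)-4-bromo-6-methoxyphenyl]-3-[4-(benzyloxy)-3-methoxyphenyl]propanoyl]-1,3-oxazolidin-2-one
Product: 20 (2R)-2-[2-(benzyloxy)-4-bromo-6-methoxyphenyl]-3-[4-(benzyloxy)-3-methoxyphenyl]propan-1-ol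
Conditions: LiBH4, MeOH (1 equiv), THF, 0 °C
Reagents that add atoms: none
Why: Reductive removal of the auxiliary; hydride attack at the exocyclic carbonyl is faster than enolisation at 0 °C, so the α-aryl centre should be kept, and the aryl bromide and benzyl ethers are inert.

Step 16
Reactants: 20 (2R)-2-[2-(benzyloxy)-4-bromo-6-methoxyphenyl]-3-[4-(benzyloxy)-3-methoxyphenyl]propan-1-ol
Product: 21 {[(2R)-2-[2-(benzyloxy)-4-bromo-6-methoxyphenyl]-3-[4-(benzyloxy)-3-methoxyphenyl]propyl]oxy}(tert-butyl)dimethylsilane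
Conditions: t-BuMe2SiCl, imidazole, DMF, rt
Reagents that add atoms: tert-butyldimethylsilyl chloride CC(C)(C)[Si](C)(C)Cl
Why: Standard silylation of the primary alcohol, which keeps it out of the coupling and the oxidation.

Step 17
Reactants: 7 tert-butyl{[(2R,3S)-2-{4-methoxy-3-[(triisopropylsilyl)oxy]phenyl}-4-methylidenetetrahydrofuran-3-yl]methoxy}dimethylsilane; 21 {[(2R)-2-[2-(benzyloxy)-4-bromo-6-methoxyphenyl]-3-[4-(benzyloxy)-3-methoxyphenyl]propyl]oxy}(tert-butyl)dimethylsilane
Product: 23 (2R,3S,4S)-4-{3-(benzyloxy)-4-[(2R)-3-[4-(benzyloxy)-3-methoxyphenyl]-1-[(tert-butyldimethylsilyl)oxy]propan-2-yl]-5-methoxybenzyl}-3-{[(tert-butyldimethylsilyl)oxy]methyl}-2-{4-methoxy-3-[(triisopropylsilyl)oxy]phenyl}tetrahydrofuran, via B-alkyl-9-BBN adduct 22 (not isolated)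
Conditions: 9-BBN, THF, 0 °C → rt; then 21, PdCl2(dppf) (cat.), AsPh3, aq. K3PO4, DMF, 50 °C
Reagents that add atoms: none
Why: Hydroboration followed by B-alkyl Suzuki–Miyaura coupling. 9-BBN places boron on the terminal carbon and hydrogen on C4 from the face opposite the neighbouring C3 CH2OSi arm, so the new CH2 arm should end cis to it (4S); the primary borane then couples with the aryl bromide without touching any stereocentre.

Step 18
Reactants: 23 (2R,3S,4S)-4-{3-(benzyloxy)-4-[(2R)-3-[4-(benzyloxy)-3-methoxyphenyl]-1-[(tert-butyldimethylsilyl)oxy]propan-2-yl]-5-methoxybenzyl}-3-{[(tert-butyldimethylsilyl)oxy]methyl}-2-{4-methoxy-3-[(triisopropylsilyl)oxy]phenyl}tetrahydrofuran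
Product: 24 5-{[(3S,4S,5R)-4-{[(tert-butyldimethylsilyl)oxy]methyl}-5-{4-methoxy-3-[(triisopropylsilyl)oxy]phenyl}tetrahydrofuran-3-yl]methyl}-2-[(2R)-1-[(tert-butyldimethylsilyl)oxy]-3-(4-hydroxy-3-methoxyphenyl)propan-2-yl]-3-methoxyphenol
Conditions: H2 (1 atm), Pd/C, EtOAc, rt
Reagents that add atoms: none
Why: Hydrogenolysis of two aryl benzyl ethers under neutral conditions at atmospheric pressure; the cyclic benzylic ether of the tetrahydrofuran and the silyl ethers should persist, and the dihydrobenzofuran is not yet present.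

Step 19
Reactants: 24 5-{[(3S,4S,5R)-4-{[(tert-butyldimethylsilyl)oxy]methyl}-5-{4-methoxy-3-[(triisopropylsilyl)oxy]phenyl}tetrahydrofuran-3-yl]methyl}-2-[(2R)-1-[(tert-butyldimethylsilyl)oxy]-3-(4-hydroxy-3-methoxyphenyl)propan-2-yl]-3-methoxyphenol
Product: 26 4-[(2S,3R)-3-{[(tert-butyldimethylsilyl)oxy]methyl}-6-{[(3S,4S,5R)-4-{[(tert-butyldimethylsilyl)oxy]methyl}-5-{4-methoxy-3-[(triisopropylsilyl)oxy]phenyl}tetrahydrofuran-3-yl]methyl}-4-methoxy-2,3-dihydro-1-benzofuran-2-yl]-2-methoxyphenol, via para-quinone methide 25 (not isolated)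
Conditions: Ag2O (1.2 equiv), CH2Cl2, rt, dark
Reagents that add atoms: none
Why: Ag2O removes two electrons and two protons from the 4-alkyl-2-methoxyphenol (the phenol O–H and the benzylic C–H para to it) to give para-quinone methide 25; this is the known silver oxide oxidation of 4-alkylguaiacols, and the closure is the intramolecular form of the phenol addition that closes the ring in biomimetic dihydrobenzofuran neolignan couplings. The ring B hydroxyl ortho to C3a adds to the exocyclic carbon of 25 in a 5-exo-trig oxa-conjugate addition that forms O1–C2 and restores the aromatic guaiacyl ring. The new centre C2 is controlled by C3: the arrangement with the aryl group anti to the CH2OSi arm is favoured in both transition state and product, and since the mildly basic medium lets the addition revert through the phenoxide, the mixture should settle on the 2,3-trans isomer (2S,3R). Chemoselectivity rests on the substrate: only the guaiacyl ring has a free hydroxyl para to an sp3 C–H bond, ring A is silylated, and the ring B phenol is of the less easily oxidised resorcinol type with hydrogen para to oxygen. The five-membered closure should outrun tautomerisation of 25 to a styrene and attack by outside nucleophiles. Over-oxidation of 26 towards the benzofuran is limited by using little more than one equivalent of oxidant and stopping when 24 is consumed.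

Step 20
Reactants: 26 4-[(2S,3R)-3-{[(tert-butyldimethylsilyl)oxy]methyl}-6-{[(3S,4S,5R)-4-{[(tert-butyldimethylsilyl)oxy]methyl}-5-{4-methoxy-3-[(triisopropylsilyl)oxy]phenyl}tetrahydrofuran-3-yl]methyl}-4-methoxy-2,3-dihydro-1-benzofuran-2-yl]-2-methoxyphenol
Product: 27 5-[(2R,3S,4S)-4-{[(2S,3R)-2-(4-hydroxy-3-methoxyphenyl)-3-(hydroxymethyl)-4-methoxy-2,3-dihydro-1-benzofuran-6-yl]methyl}-3-(hydroxymethyl)tetrahydrofuran-2-yl]-2-methoxyphenol (CNP0242386.1)
Conditions: Bu4NF, AcOH, THF, 0 °C → rt
Reagents that add atoms: none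
Why: Fluoride cleavage of one aryl and two alkyl silyl ethers; acetic acid buffers the medium so the para-hydroxybenzyl aryl ether is not held as its phenoxide, and any reversible opening would in any case return the trans ring.

## Compound list

1 | isovanillin (3-hydroxy-4-methoxybenzaldehyde) | COc1ccc(C=O)cc1O | starting material
2 | 4-methoxy-3-[(triisopropylsilyl)oxy]benzaldehyde | COc1ccc(C=O)cc1O[Si](C(C)C)(C(C)C)C(C)C | intermediate
3 | rac-1-{4-methoxy-3-[(triisopropylsilyl)oxy]phenyl}prop-2-en-1-ol | COc1ccc(C(O)C=C)cc1O[Si](C(C)C)(C(C)C)C(C)C | intermediate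
4 | (S)-{4-methoxy-3-[(triisopropylsilyl)oxy]phenyl}[(2R)-oxiran-2-yl]methanol | COc1ccc([C@H](O)[C@H]2CO2)cc1O[Si](C(C)C)(C(C)C)C(C)C | intermediate
5 | triisopropyl{2-methoxy-5-[(S)-[(2R)-oxiran-2-yl](prop-2-yn-1-yloxy)methyl]phenoxy}silane | COc1ccc([C@H](OCC#C)[C@H]2CO2)cc1O[Si](C(C)C)(C(C)C)C(C)C | intermediate
6 | [(2R,3S)-2-{4-methoxy-3-[(triisopropylsilyl)oxy]phenyl}-4-methylidenetetrahydrofuran-3-yl]methanol | COc1ccc([C@@H]2OCC(=C)[C@H]2CO)cc1O[Si](C(C)C)(C(C)C)C(C)C | intermediate
7 | tert-butyl{[(2R,3S)-2-{4-methoxy-3-[(triisopropylsilyl)oxy]phenyl}-4-methylidenetetrahydrofuran-3-yl]methoxy}dimethylsilane | COc1ccc([C@@H]2OCC(=C)[C@H]2CO[Si](C)(C)C(C)(C)C)cc1O[Si](C(C)C)(C(C)C)C(C)C | intermediate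
8 | [4-(benzyloxy)-3-methoxyphenyl]methanol | COc1cc(CO)ccc1OCc1ccccc1 | starting material
9 | 1-(benzyloxy)-4-(bromomethyl)-2-methoxybenzene | COc1cc(CBr)ccc1OCc1ccccc1 | intermediate
10 | 4-bromo-2,6-dimethoxybenzaldehyde | COc1cc(Br)cc(OC)c1C=O | starting material
11 | 4-bromo-2-hydroxy-6-methoxybenzaldehyde | COc1cc(Br)cc(O)c1C=O | intermediate
12 | 2-(benzyloxy)-4-bromo-6-methoxybenzaldehyde | COc1cc(Br)cc(OCc2ccccc2)c1C=O | intermediate
13 | 1-(benzyloxy)-5-bromo-3-methoxy-2-(2-methoxyethenyl)benzene (E/Z mixture) | COC=Cc1c(OC)cc(Br)cc1OCc1ccccc1 | intermediate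
14 | 2-[2-(benzyloxy)-4-bromo-6-methoxyphenyl]acetaldehyde | COc1cc(Br)cc(OCc2ccccc2)c1CC=O | intermediate
15 | 2-[2-(benzyloxy)-4-bromo-6-methoxyphenyl]acetic acid | COc1cc(Br)cc(OCc2ccccc2)c1CC(=O)O | intermediate
16 | 2-[2-(benzyloxy)-4-bromo-6-methoxyphenyl]acetic pivalic anhydride | COc1cc(Br)cc(OCc2ccccc2)c1CC(=O)OC(=O)C(C)(C)C | intermediate (not isolated)
17 | (4R)-4-benzyl-3-{2-[2-(benzyloxy)-4-bromo-6-methoxyphenyl]acetyl}-1,3-oxazolidin-2-one | COc1cc(Br)cc(OCc2ccccc2)c1CC(=O)N1C(=O)OC[C@H]1Cc1ccccc1 | intermediate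
18 | sodium (Z)-enolate of 17 | [Na+].[O-]/C(=C\c1c(OC)cc(Br)cc1OCc1ccccc1)N1C(=O)OC[C@H]1Cc1ccccc1 | intermediate (not isolated)
19 | (4R)-4-benzyl-3-[(2R)-2-[2-(benzyloxy)-4-bromo-6-methoxyphenyl]-3-[4-(benzyloxy)-3-methoxyphenyl]propanoyl]-1,3-oxazolidin-2-one | O=C(N1C(=O)OC[C@H]1Cc1ccccc1)[C@H](Cc1ccc(OCc2ccccc2)c(OC)c1)c1c(OC)cc(Br)cc1OCc1ccccc1 | intermediate
20 | (2R)-2-[2-(benzyloxy)-4-bromo-6-methoxyphenyl]-3-[4-(benzyloxy)-3-methoxyphenyl]propan-1-ol | OC[C@H](Cc1ccc(OCc2ccccc2)c(OC)c1)c1c(OC)cc(Br)cc1OCc1ccccc1 | intermediate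
21 | {[(2R)-2-[2-(benzyloxy)-4-bromo-6-methoxyphenyl]-3-[4-(benzyloxy)-3-methoxyphenyl]propyl]oxy}(tert-butyl)dimethylsilane | CC(C)(C)[Si](C)(C)OC[C@H](Cc1ccc(OCc2ccccc2)c(OC)c1)c1c(OC)cc(Br)cc1OCc1ccccc1 | intermediate
22 | 9-{[(3S,4S,5R)-4-{[(tert-butyldimethylsilyl)oxy]methyl}-5-{4-methoxy-3-[(triisopropylsilyl)oxy]phenyl}tetrahydrofuran-3-yl]methyl}-9-borabicyclo[3.3.1]nonane | COc1ccc([C@@H]2OC[C@@H](CB3C4CCCC3CCC4)[C@H]2CO[Si](C)(C)C(C)(C)C)cc1O[Si](C(C)C)(C(C)C)C(C)C | intermediate (not isolated)
23 | (2R,3S,4S)-4-{3-(benzyloxy)-4-[(2R)-3-[4-(benzyloxy)-3-methoxyphenyl]-1-[(tert-butyldimethylsilyl)oxy]propan-2-yl]-5-methoxybenzyl}-3-{[(tert-butyldimethylsilyl)oxy]methyl}-2-{4-methoxy-3-[(triisopropylsilyl)oxy]phenyl}tetrahydrofuran | COc1ccc([C@@H]2OC[C@@H](Cc3cc(OC)c([C@H](CO[Si](C)(C)C(C)(C)C)Cc4ccc(OCc5ccccc5)c(OC)c4)c(OCc4ccccc4)c3)[C@H]2CO[Si](C)(C)C(C)(C)C)cc1O[Si](C(C)C)(C(C)C)C(C)C | intermediate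
24 | 5-{[(3S,4S,5R)-4-{[(tert-butyldimethylsilyl)oxy]methyl}-5-{4-methoxy-3-[(triisopropylsilyl)oxy]phenyl}tetrahydrofuran-3-yl]methyl}-2-[(2R)-1-[(tert-butyldimethylsilyl)oxy]-3-(4-hydroxy-3-methoxyphenyl)propan-2-yl]-3-methoxyphenol | COc1ccc([C@@H]2OC[C@@H](Cc3cc(OC)c([C@H](CO[Si](C)(C)C(C)(C)C)Cc4ccc(O)c(OC)c4)c(O)c3)[C@H]2CO[Si](C)(C)C(C)(C)C)cc1O[Si](C(C)C)(C(C)C)C(C)C | intermediate
25 | para-quinone methide of 24: 2-methoxy-4-alkylidenecyclohexa-2,5-dien-1-one with the exocyclic C=C at the future C2 and C3 unchanged (R) | COC1=CC(=C[C@@H](CO[Si](C)(C)C(C)(C)C)c2c(O)cc(C[C@@H]3CO[C@@H](c4ccc(OC)c(O[Si](C(C)C)(C(C)C)C(C)C)c4)[C@@H]3CO[Si](C)(C)C(C)(C)C)cc2OC)C=CC1=O | intermediate (not isolated)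
26 | 4-[(2S,3R)-3-{[(tert-butyldimethylsilyl)oxy]methyl}-6-{[(3S,4S,5R)-4-{[(tert-butyldimethylsilyl)oxy]methyl}-5-{4-methoxy-3-[(triisopropylsilyl)oxy]phenyl}tetrahydrofuran-3-yl]methyl}-4-methoxy-2,3-dihydro-1-benzofuran-2-yl]-2-methoxyphenol | COc1ccc([C@@H]2OC[C@@H](Cc3cc(OC)c4c(c3)O[C@H](c3ccc(O)c(OC)c3)[C@H]4CO[Si](C)(C)C(C)(C)C)[C@H]2CO[Si](C)(C)C(C)(C)C)cc1O[Si](C(C)C)(C(C)C)C(C)C | intermediate
27 | 5-[(2R,3S,4S)-4-{[(2S,3R)-2-(4-hydroxy-3-methoxyphenyl)-3-(hydroxymethyl)-4-methoxy-2,3-dihydro-1-benzofuran-6-yl]methyl}-3-(hydroxymethyl)tetrahydrofuran-2-yl]-2-methoxyphenol | COc1ccc([C@@H]2OC[C@@H](Cc3cc(OC)c4c(c3)O[C@H](c3ccc(O)c(OC)c3)[C@H]4CO)[C@H]2CO)cc1O | target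

## Step count and least certain steps

Total: 20 steps. Longest linear sequence: 13 steps (steps 8–16 from 10, then steps 17–20). The tetrahydrofuran branch has 6 steps (steps 1–6) and the bromide branch 1 step (step 7).

**Step 19 (key step).** The most likely failure is oxidation running past the wanted stage or down the wrong channel: one-electron phenol coupling, tautomerisation of the quinone methide to a styrene before ring closure, or a second oxidation at C2 towards the benzofuran. The fallback installs the C2 oxygen by an aldol reaction and closes the ring without an oxidant. It sets out from acid 15, which is acylated as in step 13 but onto the enantiomeric auxiliary to give (4S)-4-benzyl-3-{2-[2-(benzyloxy)-4-bromo-6-methoxyphenyl]acetyl}-1,3-oxazolidin-2-one F1. A boron-mediated Evans syn-aldol reaction (Bu2BOTf, iPr2NEt, CH2Cl2, −78 °C) with commercial 4-(benzyloxy)-3-methoxybenzaldehyde would give the (2S,3S) aldol adduct F2; boron aldol and enolate alkylation use opposite enolate faces, hence the change of auxiliary. LiBH4 reduction gives (1S,2R)-2-[2-(benzyloxy)-4-bromo-6-methoxyphenyl]-1-[4-(benzyloxy)-3-methoxyphenyl]propane-1,3-diol F3, and selective silylation of the primary hydroxyl gives the mono-silyl ether F4. Coupling with borane 22 as in step 17 gives the benzylic alcohol analogue of 23, F5, and hydrogenolysis as in step 18 gives the benzylic alcohol analogue of 24, F6. Mild acid (pyridinium p-toluenesulfonate, CH2Cl2, 0 °C) then ionises the para-hydroxybenzylic alcohol and the ring B phenol closes the ring under thermodynamic control, returning to the route at 26.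

**Step 17.** The most likely failure is poor facial selectivity in the hydroboration, giving the C4 epimer, because the C2 aryl group on the other face competes with the C3 arm. The fallback replaces hydroboration by hydrogenation of a benzylidene tetrahydrofuran. It sets out from epoxy propargyl ether 5 and bromide 21: Sonogashira coupling (Pd(PPh3)2Cl2, CuI, Et3N, 60 °C) gives the aryl alkyne F7. Cyclisation with Cp2TiCl as in step 5 gives the 4-benzylidene tetrahydrofuran alcohol F8, and silylation as in step 6 gives its silyl ether F9. Hydrogenation over Pd/C then adds hydrogen to the trisubstituted alkene from the face opposite the C3 arm and removes both benzyl groups in the same operation, returning to the route at 24.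

**Step 14.** The most likely failure is sluggish alkylation of the enolate flanked by two ortho substituents, with loss of the acyl group through a ketene or partial epimerisation on warming. The fallback forms the same C–C bond by an aldol reaction and then removes the hydroxyl. It sets out from acid 15 and proceeds through the (4S)-imide F1 and the syn-aldol adduct F2 described under step 19. Ionic deoxygenation of the electron-rich benzylic alcohol (Et3SiH, BF3·OEt2, CH2Cl2, −78 °C) gives (4S)-4-benzyl-3-[(2R)-2-[2-(benzyloxy)-4-bromo-6-methoxyphenyl]-3-[4-(benzyloxy)-3-methoxyphenyl]propanoyl]-1,3-oxazolidin-2-one F13. LiBH4 reduction as in step 15 returns to the route at 20.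

**Step 4.** The most likely failure is Payne rearrangement or opening of the epoxide under the alkoxide conditions, which would scramble the position of the ether. The fallback makes the ether before the epoxide. It sets out from racemic alcohol 3, which is resolved with diisopropyl D-(−)-tartrate beyond half conversion so that (R)-1-{4-methoxy-3-[(triisopropylsilyl)oxy]phenyl}prop-2-en-1-ol F10 is recovered. O-Propargylation (NaH, propargyl bromide) gives the allyl propargyl ether F11, and epoxidation of the terminal alkene with mCPBA gives the oxirane F12 as a mixture of epimers at the oxirane carbon. Both epimers converge on the same radical under the conditions of step 5, returning to the route at 6.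

## Further compounds

F1 | step 19 | (4S)-4-benzyl-3-{2-[2-(benzyloxy)-4-bromo-6-methoxyphenyl]acetyl}-1,3-oxazolidin-2-one | COc1cc(Br)cc(OCc2ccccc2)c1CC(=O)N1C(=O)OC[C@@H]1Cc1ccccc1
F2 | step 19 | (4S)-4-benzyl-3-[(2S,3S)-2-[2-(benzyloxy)-4-bromo-6-methoxyphenyl]-3-[4-(benzyloxy)-3-methoxyphenyl]-3-hydroxypropanoyl]-1,3-oxazolidin-2-one | O=C(N1C(=O)OC[C@@H]1Cc1ccccc1)[C@H]([C@H](O)c1ccc(OCc2ccccc2)c(OC)c1)c1c(OC)cc(Br)cc1OCc1ccccc1
F3 | step 19 | (1S,2R)-2-[2-(benzyloxy)-4-bromo-6-methoxyphenyl]-1-[4-(benzyloxy)-3-methoxyphenyl]propane-1,3-diol | OC[C@H]([C@H](O)c1ccc(OCc2ccccc2)c(OC)c1)c1c(OC)cc(Br)cc1OCc1ccccc1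
F4 | step 19 | (1S,2R)-2-[2-(benzyloxy)-4-bromo-6-methoxyphenyl]-1-[4-(benzyloxy)-3-methoxyphenyl]-3-[(tert-butyldimethylsilyl)oxy]propan-1-ol | CC(C)(C)[Si](C)(C)OC[C@H]([C@H](O)c1ccc(OCc2ccccc2)c(OC)c1)c1c(OC)cc(Br)cc1OCc1ccccc1
F5 | step 19 | benzylic alcohol analogue of 23, (1S,2R) in the propyl chain, hydroxyl on the carbon bearing the 4-(benzyloxy)-3-methoxyphenyl group | COc1ccc([C@@H]2OC[C@@H](Cc3cc(OC)c([C@H](CO[Si](C)(C)C(C)(C)C)[C@H](O)c4ccc(OCc5ccccc5)c(OC)c4)c(OCc4ccccc4)c3)[C@H]2CO[Si](C)(C)C(C)(C)C)cc1O[Si](C(C)C)(C(C)C)C(C)C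
F6 | step 19 | benzylic alcohol analogue of 24, (1S,2R) in the propyl chain, both phenols free | COc1ccc([C@@H]2OC[C@@H](Cc3cc(OC)c([C@H](CO[Si](C)(C)C(C)(C)C)[C@H](O)c4ccc(O)c(OC)c4)c(O)c3)[C@H]2CO[Si](C)(C)C(C)(C)C)cc1O[Si](C(C)C)(C(C)C)C(C)C
F7 | step 17 | aryl alkyne from 5 and 21: the propargyl terminus of 5 bonded to the former C–Br carbon of 21 | COc1ccc([C@H](OCC#Cc2cc(OC)c([C@H](CO[Si](C)(C)C(C)(C)C)Cc3ccc(OCc4ccccc4)c(OC)c3)c(OCc3ccccc3)c2)[C@H]2CO2)cc1O[Si](C(C)C)(C(C)C)C(C)C
F8 | step 17 | [(2R,3S)-4-benzylidene tetrahydrofuran-3-yl]methanol carrying the ring A aryl group at C2 and the benzyl-protected eastern half on the alkene (E/Z mixture) | COc1ccc([C@@H]2OCC(=Cc3cc(OC)c([C@H](CO[Si](C)(C)C(C)(C)C)Cc4ccc(OCc5ccccc5)c(OC)c4)c(OCc4ccccc4)c3)[C@H]2CO)cc1O[Si](C(C)C)(C(C)C)C(C)C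
F9 | step 17 | tert-butyldimethylsilyl ether of F8 | COc1ccc([C@@H]2OCC(=Cc3cc(OC)c([C@H](CO[Si](C)(C)C(C)(C)C)Cc4ccc(OCc5ccccc5)c(OC)c4)c(OCc4ccccc4)c3)[C@H]2CO[Si](C)(C)C(C)(C)C)cc1O[Si](C(C)C)(C(C)C)C(C)C
F10 | step 4 | (R)-1-{4-methoxy-3-[(triisopropylsilyl)oxy]phenyl}prop-2-en-1-ol | COc1ccc([C@H](O)C=C)cc1O[Si](C(C)C)(C(C)C)C(C)C
F11 | step 4 | triisopropyl{2-methoxy-5-[(R)-1-(prop-2-yn-1-yloxy)prop-2-en-1-yl]phenoxy}silane | COc1ccc([C@H](OCC#C)C=C)cc1O[Si](C(C)C)(C(C)C)C(C)C
F12 | step 4 | triisopropyl{2-methoxy-5-[(S)-oxiran-2-yl(prop-2-yn-1-yloxy)methyl]phenoxy}silane, mixture of epimers at the oxirane carbon | COc1ccc([C@H](OCC#C)C2CO2)cc1O[Si](C(C)C)(C(C)C)C(C)C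
F13 | step 14 | (4S)-4-benzyl-3-[(2R)-2-[2-(benzyloxy)-4-bromo-6-methoxyphenyl]-3-[4-(benzyloxy)-3-methoxyphenyl]propanoyl]-1,3-oxazolidin-2-one | O=C(N1C(=O)OC[C@@H]1Cc1ccccc1)[C@H](Cc1ccc(OCc2ccccc2)c(OC)c1)c1c(OC)cc(Br)cc1OCc1ccccc1
A1 | alternative 1 | 3-{[(3S,4S,5R)-5-[3-(benzyloxy)-4-methoxyphenyl]-4-{[(tert-butyldimethylsilyl)oxy]methyl}tetrahydrofuran-3-yl]methyl}cyclobut-2-en-1-one | O=C1C=C(C[C@@H]2CO[C@@H](c3ccc(OC)c(OCc4ccccc4)c3)[C@@H]2CO[Si](C)(C)C(C)(C)C)C1
A2 | alternative 1 | triisopropylsilyl ynol ether carrying the CH(CH2OSi) and CH(OSi)(aryl) centres of the eastern half | CC(C)[Si](OC#C[C@H](CO[Si](C)(C)C(C)(C)C)[C@H](O[Si](C)(C)C(C)(C)C)c1ccc(OCc2ccccc2)c(OC)c1)(C(C)C)C(C)C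
A3 | alternative 1 | 2-substituted 5-alkylresorcinol mono(triisopropylsilyl) ether joining both halves | COc1ccc([C@@H]2OC[C@@H](Cc3cc(O[Si](C(C)C)(C(C)C)C(C)C)c([C@H](CO[Si](C)(C)C(C)(C)C)[C@H](O[Si](C)(C)C(C)(C)C)c4ccc(OCc5ccccc5)c(OC)c4)c(O)c3)[C@H]2CO[Si](C)(C)C(C)(C)C)cc1OCc1ccccc1
A4 | alternative 2 | (2S)-7-bromo-5-methoxy-2-[3-methoxy-4-(pivaloyloxy)phenyl]chroman-4-one | O=C1C[C@@H](c2ccc(OC(=O)C(C)(C)C)c(OC)c2)Oc2cc(Br)cc(OC)c12
A5 | alternative 2 | trans methyl (2S,3S)-6-bromo-4-methoxy-2-[3-methoxy-4-(pivaloyloxy)phenyl]-2,3-dihydro-1-benzofuran-3-carboxylate | Brc1cc(OC)c2c(c1)O[C@H](c1ccc(OC(=O)C(C)(C)C)c(OC)c1)[C@H]2C(=O)OC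
A6 | alternative 3 | 5-aryl-furan-2(5H)-one whose aryl group is the silyl- and benzyl-protected (2S,3R)-dihydrobenzofuran unit attached through C6 | O=C1C=C[C@@H](O1)c1cc(OC)c2c(c1)O[C@H](c1ccc(OCc3ccccc3)c(OC)c1)[C@H]2CO[Si](C)(C)C(C)(C)C
A7 | alternative 3 | ({[3-(benzyloxy)-4-methoxyphenyl]chloromethoxy}methyl)trimethylsilane | COc1ccc(C(Cl)OC[Si](C)(C)C)cc1OCc1ccccc1
A8 | alternative 3 | cis-fused 3,7-dioxabicyclo[3.3.0]octan-2-one with both aryl groups on the convex face | COc1ccc([C@@H]2OC[C@@H]3[C@H]2C(=O)O[C@H]3c2cc(OC)c3c(c2)O[C@H](c2ccc(OCc4ccccc4)c(OC)c2)[C@H]3CO[Si](C)(C)C(C)(C)C)cc1OCc1ccccc1
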